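Subtract the target from the charge in the north-east flask and a leftover remains, substrate plus dormant form. Call it the pool; this text follows how it shrinks.

| flask | substrate | free enzyme | temperature | remark | time |
|---|---|---|---|---|---|
| north-east | 0.020 M | 2 µM | 25 °C | the very flask that is asked about, followed so far |  |
| east | 0.020 M | 2 µM | 20 °C | run made earlier |  |
| flask | 0.020 M | 2.0 µM | 25 °C |  | 2.5 h |

- north-east (time / min: target / %, substrate / %): 12.0: 43.8, 27.4; 20.0: 51.4, 23.3; 30.0: 55.8, 21.3; 40.0: 60.9, 19.0; 60.0: 66.6, 16.9; 90.0: 72.2, 14.5; 150: 78.6, 11.0
- east (time / min: target / %, substrate / %): 12.0: 48.7, 29.8; 20.0: 54.8, 21.9; 30.0: 58.0, 20.7; 40.0: 61.8, 17.4; 60.0: 66.0, 15.3; 90.0: 72.0, 13.2; 150: 77.4, 10.8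

(each reading ± 0.5 percentage points)

- target taken out counts as made
- steps thought possible: free enzyme -> unfolded enzyme; substrate <-> dormant form; substrate + free enzyme -> target + free enzyme
- additions bring no volume worth counting

- beta: at 2.5 h add free enzyme, 100 % of the amount charged, then wait 80 min
- epsilon: change nothing and wait 80 min more
- gamma: at 2.5 h take out 90 % of the target then present, then wait 80 min
- theta: at 2.5 h raise the temperature by 10 K, then wait 80 min

* target, in percent of the substrate first charged, at 2.5 h
* the option that brings most further target ("none" if no option brings more than 2 percentage points) (beta / epsilon / gamma / theta / none)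
* target present, with what was taken out counted in, in percent of the substrate first charged, after epsilon
* target present, with what was taken out counted in, in percent of the substrate first charged, after theta

Target opens steeply in the north-east flask: 43.8 % by 12.0 min, an average of 0.0365 min⁻¹ of the charge. The first landmark is where substrate meets dormant form. Substrate began as the whole pool, yet at that reading it stands at 27.4 % against 28.8 % of dormant form. From there the two travel together, and at 150 min substrate is still about half of the pool. From that reading on I therefore treat the exchange as quick (a rapid pre-equilibrium) and let the pool stand for substrate.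

The knee comes next. Target gains 0.00475 min⁻¹ between 20.0 min and 40.0 min, but 0.00107 min⁻¹ between 90.0 min and 150 min, while the pool at the middle of those spans falls from 44.2 % to 24.6 %. That gives a reading of the apparent order:

order = ln(slope ratio) / ln(pool ratio) = 2.55

At such an order the pool, raised to the power one minus the order, climbs straight with time, so the curve reaches no level in these readings. The slope of that line is:

clock = 0.0605 min⁻¹

I call this the drain clock. You wind it forward by adding clock times time, then undo the power.

Now is the last reading, 78.6 %. Waiting 80 min gives:

pool left = 16.9 %, so target = 83.1 %

Gamma runs the same, since no listed step leads back from target. Doubling free enzyme should double the clock, which gives 85.8 %, so of these options I choose beta. For theta I have no run at the raised temperature, so that choice stays untested against it.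

The forecast gives 78.5 %, 81.4 % after epsilon, which is less than my figure, 82 % after theta, and picks beta: “Heating speeds catalysis and frees substrate but kills enzyme faster”.

The flask gives 78.7 %, then 83.1 % after epsilon and 82.7 % after theta. The best option is beta, bringing 7.3 percentage points against 4.4 points for epsilon.

    free enzyme → unfolded enzyme (k = 1.80 × 10⁻⁵ s⁻¹, Ea = 212 kJ mol⁻¹)
    substrate ⇌ dormant form (K = 0.940, k = 0.00160 s⁻¹, Ea = 92.0 kJ mol⁻¹, ΔH = −15.0 kJ mol⁻¹)
    substrate + free enzyme → target + free enzyme, rate k3*[substrate]^2.5*[free enzyme]/(1 + ([substrate]/Kh3)^2.5) (29.0 mM, k = 6.90 × 10⁵ M⁻²·⁵ s⁻¹, Ea = 15.0 kJ mol⁻¹)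
    (constants at 25 °C)

At 150 min the clock puts the pool's drain time, the pool divided by its rate of fall, at 279 min, far longer than the forward half-life of 7.2 min for substrate going to dormant form. The flask then holds 10.8 % of substrate beside 10.5 % of dormant form. In the neighbour with 0.080 M of substrate, a 4.00-fold concentration multiplies the clock by 8.56, which puts target at 94.0 % after 2.5 h. That neighbour computes to 93.6 %.

The data are simulated for substances that don't exist; the scatter is artificial.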